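**Strategy.** The cyclohexane is disconnected at two ring bonds at once: C3–C4 (isopropenyl-bearing CH to the methyl/vinyl quaternary carbon) and C1–C2 (side-chain-bearing CH to the carbinol carbon). Read backwards, C2 is an aldehyde, the vinyl-bearing C4 with its C3 neighbour is a Claisen retron, and the C1 side chain, seen as an oxidised 2-propenyl group, makes C1–C2–OH a carbonyl-ene retron. An acyclic neryl-type 3-methylbuta-1,3-dienyl ether therefore gives, under a chiral aluminium Lewis acid, a [3,3] shift and an ene ring closure in one flask, setting all four ring stereocentres. The tertiary alcohol and both acetates follow from the new allylic alcohol.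

Key step: step 7

Remark: the (R)-configured aluminium aryloxide of step 7 is assumed to induce the configuration drawn; should the sense be opposite, its enantiomer is used.

**Step 1**
Reactants: 1 nerol; 2 but-3-yn-2-one
Product: 3 (3E)-4-{[(2Z)-3,7-dimethylocta-2,6-dien-1-yl]oxy}but-3-en-2-one
Conditions: DABCO (10 mol %), CH2Cl2, 0 → 23 °C
Reagents that add atoms: none
Why: Amine-catalysed oxa-Michael addition of the primary alcohol to the ynone should give the (E)-β-alkoxy enone, which both masks the alcohol and carries the future aldehyde and isopropenyl carbons.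

**Step 2**
Reactants: 3 (3E)-4-{[(2Z)-3,7-dimethylocta-2,6-dien-1-yl]oxy}but-3-en-2-one
Product: 4 (4Z)-4-methyl-6-{[(1E)-3-oxobut-1-en-1-yl]oxy}hex-4-enal
Conditions: O3 (1.0 equiv, Sudan Red 7B end point), CH2Cl2/MeOH, −78 °C; then Me2S, −78 → 23 °C
Reagents that add atoms: ozone, [O-][O+]=O
Why: Ozonolysis with reductive work-up should cleave the electron-rich isopropylidene alkene ahead of the allylic-ether alkene and the push–pull enone alkene when ozone is dosed to the dye end point.

**Step 3**
Reactants: 4 (4Z)-4-methyl-6-{[(1E)-3-oxobut-1-en-1-yl]oxy}hex-4-enal; 5 ethyl 2-[bis(2,2,2-trifluoroethoxy)phosphoryl]propanoate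
Product: 6 ethyl (2Z,6Z)-2,6-dimethyl-8-{[(1E)-3-oxobut-1-en-1-yl]oxy}octa-2,6-dienoate
Conditions: 5, KN(SiMe3)2, 18-crown-6, THF, −78 °C; then 4
Reagents that add atoms: none
Why: The Still–Gennari variant of the Horner–Wadsworth–Emmons olefination should give the (Z)-trisubstituted enoate by fast, irreversible elimination, and the preformed phosphonate anion leaves the methyl ketone alone.

**Step 4**
Reactants: 6 ethyl (2Z,6Z)-2,6-dimethyl-8-{[(1E)-3-oxobut-1-en-1-yl]oxy}octa-2,6-dienoate
Product: 7 ethyl (2Z,6Z)-2,6-dimethyl-8-{[(1E)-3-methylbuta-1,3-dien-1-yl]oxy}octa-2,6-dienoate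
Conditions: Ph3PCH3Br, NaN(SiMe3)2, THF, 0 °C
Reagents that add atoms: methyltriphenylphosphonium bromide, C[P+](c1ccccc1)(c1ccccc1)c1ccccc1.[Br-]
Why: Wittig methylenation of the vinylogous-ester ketone should proceed by 1,2-addition of the unstabilised ylide, faster than attack on the hindered conjugated ester and without touching the (E)-enol ether geometry.

**Step 5**
Reactants: 7 ethyl (2Z,6Z)-2,6-dimethyl-8-{[(1E)-3-methylbuta-1,3-dien-1-yl]oxy}octa-2,6-dienoate
Product: 8 (2Z,6Z)-2,6-dimethyl-8-{[(1E)-3-methylbuta-1,3-dien-1-yl]oxy}octa-2,6-dien-1-ol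
Conditions: iBu2AlH (2.5 equiv), THF, −78 °C; Rochelle salt work-up
Reagents that add atoms: none
Why: 1,2-Reduction of the enoate by the aluminium hydride at low temperature in a coordinating solvent should give the (Z)-allylic alcohol without alkene isomerisation or reaction at the dienyl ether.

**Step 6**
Reactants: 8 (2Z,6Z)-2,6-dimethyl-8-{[(1E)-3-methylbuta-1,3-dien-1-yl]oxy}octa-2,6-dien-1-ol
Product: 9 triethyl{[(2Z,6Z)-2,6-dimethyl-8-{[(1E)-3-methylbuta-1,3-dien-1-yl]oxy}octa-2,6-dien-1-yl]oxy}silane
Conditions: Et3SiCl, imidazole, CH2Cl2, 0 °C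
Reagents that add atoms: chlorotriethylsilane, CC[Si](Cl)(CC)CC
Why: Silylation under buffered basic conditions is tolerated by the acid-labile dienyl ether, and the triethylsilyl ether is a poor Lewis base that is shed in the acidic work-up of step 7.

**Step 7**
Reactants: 9 triethyl{[(2Z,6Z)-2,6-dimethyl-8-{[(1E)-3-methylbuta-1,3-dien-1-yl]oxy}octa-2,6-dien-1-yl]oxy}silane
Product: 12 (1S,2S,3S,6S)-3-ethenyl-6-(3-hydroxyprop-1-en-2-yl)-3-methyl-2-(prop-1-en-2-yl)cyclohexan-1-ol, via Claisen aldehyde 10 (not isolated), via silyl ether 11 (not isolated)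
Conditions: Al(OAr)3 (1.5 equiv; Ar = (R)-3-phenyl-1,1'-binaphthalen-2-yl; from AlMe3 and ArOH, 3 equiv), toluene, −78 °C; then Me2AlCl (2 equiv), −78 → −30 °C; then 1 M HCl, THF, 0 °C
Reagents that add atoms: none
Why: The aluminium tris(aryloxide) binds the only basic oxygen, that of the allyl dienyl ether, and triggers a Claisen [3,3] shift through a chair in which the (E)-enol ether places isopropenyl and the (Z)-allyl unit places methyl pseudo-equatorial, so the bond from the isopropenyl-bearing carbon to the quaternary carbon forms with isopropenyl cis to methyl, while the chiral aryloxide pocket selects the enantiotopic face; the closest known reaction is the enantioselective Claisen rearrangement of allyl vinyl ethers promoted by chiral aluminium aryloxides. Me2AlCl then activates aldehyde 10 for a carbonyl-ene reaction of the citronellal-to-isopulegol kind, which closes the cyclohexane 6-exo-trig at the carbonyl carbon (alkene carbon to aldehyde carbon, hydrogen from the (E)-methyl group to oxygen) through a chair transition state. In that chair the isopropenyl group, the vinyl group, the aluminium-bound oxygen and the reacting alkene are equatorial and only the methyl group is axial, so the two centres set in the first event relay by substrate control to the carbinol carbon and its side-chain-bearing neighbour, giving the all-trans array. The (Z) geometry of the silyloxymethyl alkene keeps the CH2OSi hydrogens away from the carbonyl oxygen, so the new 2-propenyl unit keeps its oxygen as an allylic silyl ether instead of becoming an enol ether. The step needs the [3,3] shift to beat ion-pair pathways and the ene closure to beat Cope rearrangement of 10 to the conjugated farnesal-type enal; low temperature, a non-polar solvent and the absence of any other Lewis-basic group serve both. Dilute acid in the work-up cleaves the triethylsilyl ether of 11 to give diol 12.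

**Step 8**
Reactants: 12 (1S,2S,3S,6S)-3-ethenyl-6-(3-hydroxyprop-1-en-2-yl)-3-methyl-2-(prop-1-en-2-yl)cyclohexan-1-ol
Product: 13 (1R,2S,3S,6R)-3-ethenyl-6-[(2S)-2-(hydroxymethyl)oxiran-2-yl]-3-methyl-2-(prop-1-en-2-yl)cyclohexan-1-ol
Conditions: Ti(OtBu)4 (1.1 equiv), L-(+)-diethyl tartrate (1.3 equiv), tBuOOH, 4 Å molecular sieves, CH2Cl2, −20 °C
Reagents that add atoms: tert-butyl hydroperoxide, CC(C)(C)OO
Why: The Sharpless epoxidation is selective for the allylic alcohol alkene over the isopropenyl and vinyl groups, and its reagent-controlled facial selectivity should give the (S)-oxirane, which turns any minor enantiomer of 12 into a separable diastereomer, although the oxirane carbon is no longer stereogenic in the target.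

**Step 9**
Reactants: 13 (1R,2S,3S,6R)-3-ethenyl-6-[(2S)-2-(hydroxymethyl)oxiran-2-yl]-3-methyl-2-(prop-1-en-2-yl)cyclohexan-1-ol
Product: 14 2-[(1R,2R,3S,4S)-4-ethenyl-2-hydroxy-4-methyl-3-(prop-1-en-2-yl)cyclohexyl]-2,3-dihydroxypropyl acetate (configuration at the tertiary carbinol carbon inconsequential)
Conditions: CsOAc, AcOH, DMF, 70 °C
Reagents that add atoms: acetic acid, CC(=O)O (acetate delivered from CsOAc)
Why: SN2 opening of the 2,2-disubstituted epoxide by acetate at its CH2 terminus should give the primary acetate, and a degenerate Payne shift or acetyl migration between the two primary oxygens only epimerises a centre that becomes non-stereogenic in 15.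

**Step 10**
Reactants: 14 2-[(1R,2R,3S,4S)-4-ethenyl-2-hydroxy-4-methyl-3-(prop-1-en-2-yl)cyclohexyl]-2,3-dihydroxypropyl acetate
Product: 15 2-[(1R,2R,3S,4S)-4-ethenyl-2-hydroxy-4-methyl-3-(prop-1-en-2-yl)cyclohexyl]-2-hydroxypropane-1,3-diyl diacetate
Conditions: Ac2O (1.1 equiv), 2,4,6-collidine, CH2Cl2, −20 → 0 °C
Reagents that add atoms: acetic anhydride, CC(=O)OC(C)=O
Why: Acetylation of the remaining primary alcohol should be much faster than that of the hindered equatorial secondary alcohol or the tertiary alcohol, and it makes the two CH2OAc arms identical.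

**Compound list**
1 | nerol, (2Z)-3,7-dimethylocta-2,6-dien-1-ol | OC/C=C(C)\CCC=C(C)C | starting material
2 | but-3-yn-2-one | CC(=O)C#C | starting material
3 | (3E)-4-{[(2Z)-3,7-dimethylocta-2,6-dien-1-yl]oxy}but-3-en-2-one | CC(=O)/C=C/OC/C=C(C)\CCC=C(C)C | intermediate
4 | (4Z)-4-methyl-6-{[(1E)-3-oxobut-1-en-1-yl]oxy}hex-4-enal | CC(=O)/C=C/OC/C=C(C)\CCC=O | intermediate
5 | ethyl 2-[bis(2,2,2-trifluoroethoxy)phosphoryl]propanoate (racemic) | CCOC(=O)C(C)P(=O)(OCC(F)(F)F)OCC(F)(F)F | starting material
6 | ethyl (2Z,6Z)-2,6-dimethyl-8-{[(1E)-3-oxobut-1-en-1-yl]oxy}octa-2,6-dienoate | CCOC(=O)/C(C)=C\CC/C(C)=C\CO/C=C/C(C)=O | intermediate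
7 | ethyl (2Z,6Z)-2,6-dimethyl-8-{[(1E)-3-methylbuta-1,3-dien-1-yl]oxy}octa-2,6-dienoate | CCOC(=O)/C(C)=C\CC/C(C)=C\CO/C=C/C(C)=C | intermediate
8 | (2Z,6Z)-2,6-dimethyl-8-{[(1E)-3-methylbuta-1,3-dien-1-yl]oxy}octa-2,6-dien-1-ol | OC/C(C)=C\CC/C(C)=C\CO/C=C/C(C)=C | intermediate
9 | triethylsilyl ether of 8 | CC[Si](CC)(CC)OC/C(C)=C\CC/C(C)=C\CO/C=C/C(C)=C | intermediate
10 | (2S,3S,6Z)-3-ethenyl-3,7-dimethyl-2-(prop-1-en-2-yl)-8-(triethylsilyloxy)oct-6-enal | C=C[C@](C)(CC/C=C(C)\CO[Si](CC)(CC)CC)[C@@H](C=O)C(=C)C | intermediate (not isolated)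
11 | (1S,2S,3S,6S)-3-ethenyl-3-methyl-2-(prop-1-en-2-yl)-6-[3-(triethylsilyloxy)prop-1-en-2-yl]cyclohexan-1-ol | C=C[C@]1(C)CC[C@@H](C(=C)CO[Si](CC)(CC)CC)[C@H](O)[C@H]1C(=C)C | intermediate (not isolated)
12 | (1S,2S,3S,6S)-3-ethenyl-6-(3-hydroxyprop-1-en-2-yl)-3-methyl-2-(prop-1-en-2-yl)cyclohexan-1-ol | C=C[C@]1(C)CC[C@@H](C(=C)CO)[C@H](O)[C@H]1C(=C)C | intermediate
13 | (1R,2S,3S,6R)-3-ethenyl-6-[(2S)-2-(hydroxymethyl)oxiran-2-yl]-3-methyl-2-(prop-1-en-2-yl)cyclohexan-1-ol | C=C[C@]1(C)CC[C@@H]([C@]2(CO)CO2)[C@H](O)[C@H]1C(=C)C | intermediate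
14 | 2-[(1R,2R,3S,4S)-4-ethenyl-2-hydroxy-4-methyl-3-(prop-1-en-2-yl)cyclohexyl]-2,3-dihydroxypropyl acetate | C=C[C@]1(C)CC[C@@H](C(O)(CO)COC(C)=O)[C@H](O)[C@H]1C(=C)C | intermediate
15 | 2-[(1R,2R,3S,4S)-4-ethenyl-2-hydroxy-4-methyl-3-(prop-1-en-2-yl)cyclohexyl]-2-hydroxypropane-1,3-diyl diacetate | C=C[C@]1(C)CC[C@@H](C(O)(COC(C)=O)COC(C)=O)[C@H](O)[C@H]1C(=C)C | target

**Total step count:** 10
**Longest linear sequence:** 10 steps (from nerol 1)

**Steps most likely to fail**

Step 7. The aluminium reagent may discriminate the enantiotopic faces only weakly, and Lewis-acid ionisation of the neryl ether may erode the [3,3] pathway. The fallback sets out from 9 and secures the single enantiomer by resolution instead of induction. The cascade is run with the achiral, bulky MeAl(OAr')2 (Ar' = 4-bromo-2,6-di-tert-butylphenyl), then Me2AlCl and the same acid work-up, to give the racemic diol F1. Under the conditions of step 8, reagent control converts the two enantiomers of F1 into diastereomeric (S)-oxiranes. The unwanted diastereomeric epoxy diol F2 is removed by chromatography, and the other diastereomer is 13, where the route is rejoined.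

Step 2. Ozone may over-oxidise by also attacking the allylic-ether alkene or the enone alkene. The fallback sets out from 3: epoxidation with mCPBA (CH2Cl2, 0 °C), which discriminates more sharply for the isopropylidene alkene, gives the terminal epoxide F3. Cleavage of F3 with H5IO6 in THF/H2O returns to the route at 4.

Step 4. The basic ylide may enolise the methyl ketone, or add in conjugate fashion with loss of the alkoxy group, instead of olefinating. The fallback sets out from 6 and uses a two-stage Peterson olefination. Me3SiCH2MgCl with CeCl3 (THF, −78 °C) adds to the ketone to give the β-hydroxysilane F4. Elimination from F4 with KH in THF returns to the route at 7.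

**Further compounds**
F1 | step 7 | racemic diol, 12 together with its enantiomer | C=C[C@]1(C)CC[C@@H](C(=C)CO)[C@H](O)[C@H]1C(=C)C.C=C[C@@]1(C)CC[C@H](C(=C)CO)[C@@H](O)[C@@H]1C(=C)C
F2 | step 7 | (1S,2R,3R,6S)-3-ethenyl-6-[(2S)-2-(hydroxymethyl)oxiran-2-yl]-3-methyl-2-(prop-1-en-2-yl)cyclohexan-1-ol | C=C[C@@]1(C)CC[C@H]([C@]2(CO)CO2)[C@@H](O)[C@@H]1C(=C)C
F3 | step 2 | (3E)-4-{[(2Z)-5-(3,3-dimethyloxiran-2-yl)-3-methylpent-2-en-1-yl]oxy}but-3-en-2-one (racemic at the oxirane carbon) | CC(=O)/C=C/OC/C=C(C)\CCC1OC1(C)C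
F4 | step 4 | ethyl (2Z,6Z)-8-{[(1E)-3-hydroxy-3-methyl-4-(trimethylsilyl)but-1-en-1-yl]oxy}-2,6-dimethylocta-2,6-dienoate (racemic at the carbinol carbon) | CCOC(=O)/C(C)=C\CC/C(C)=C\CO/C=C/C(C)(O)C[Si](C)(C)C
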